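**Retrosynthetic overview**

Elemane numbering: ring C5–C10; C10 is quaternary (methyl C14, vinyl C1=C2), C9 is CH2, C8 carries the acyloxy group, C7 carries C11(=C13)–C12O2Me, C6 is the carbinol, C5 carries C4(=C3)–C15H2OH.
Feature: C9–C10(C14)–C1=C2 is an unbroken isoprene unit, and the other ring carbons C5–C6–C7–C8, oxygenated at C6 and C8, map onto a 3-alkoxycyclobutanone cut between C5 and C8.
Late disconnections: O8 ester (acylation after debenzylation), C11=C13 (ester α-methylenation), C6–OH (ketone reduction), C5–C4 (enolate alkenylation with a silylated 2-bromoallyl alcohol), C7–C11 (enolate alkylation with methyl bromoacetate), back to 5-(benzyloxy)-3-methyl-3-vinylcyclohexanone.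
Key disconnection: that cyclohexanone ⇒ 3-(benzyloxy)cyclobutanone + isoprene by a strain-release formal [4+2] annulation that makes C8–C9 and C5–C10 and closes the only ring of the target; no other ring is formed.

Key step: step 1

Assumption: the sense of asymmetric induction of the BINOL–titanium Lewis acid in step 1 cannot be predicted with confidence; the enantiomer of BINOL is chosen so that the annulation favours the drawn key-step product. C-locants in the steps are the elemane locants above.

**Route**

Step 1
Reactants: 1 3-(benzyloxy)cyclobutan-1-one; 2 isoprene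
Product: 5 (3R,5S)-5-(benzyloxy)-3-methyl-3-vinylcyclohexan-1-one (benzyloxy and vinyl cis), via titanium enolate oxocarbenium zwitterion 3 (not isolated), via tertiary allyl cation 4 (not isolated)
Conditions: BINOL (22 mol%, the antipode that furnishes (3R,5S)-5), TiCl2(OiPr)2 (20 mol%), 4 Å MS, CH2Cl2, 25 °C; then 1, 2 (3 equiv), −40 → −20 °C; cold NaHCO3 (aq.)
Reagents that add atoms: none
Why: Proposed new method: the chiral titanium Lewis acid binds the ketone oxygen and, helped by the benzyloxy lone pair, breaks the strained C5–C8 bond of 1 to the titanium enolate/oxocarbenium zwitterion 3; isoprene attacks C8 through the CH2 terminus next to its methyl-bearing carbon (tertiary allyl cation 4) and the enolate carbon C5 then bonds to C10, the closest known reaction type being the SnCl4-, TiCl4- and EtAlCl2-promoted formal [4+2] annulation of 3-alkoxycyclobutanones with allylsilanes, silyl enol ethers and carbonyl compounds, for which neither a plain 1,3-diene partner nor a chiral Lewis acid has been shown. The ring closes in a 6-(enolendo)-exo-trig mode at C10, the only cationic terminus within reach, since attack at C2 would need an eight-membered ring. C8 is set in the C8–C9 bond formation, where the BINOL ligand on titanium either selects one of the two enantiotopic ring bonds of 1 in an SN2-like opening or shields one face of the tightly bound zwitterion (precedent in kind: chiral-Lewis-acid desymmetrisation of 3-substituted cyclobutanones and enantioselective annulations of donor–acceptor cyclobutanes). C10 is set relative to C8 by a chair-like transition state with the benzyloxy group and the longer allyl arm (the future vinyl group) equatorial and the methyl group axial, which gives the cis relation of O8 and vinyl. The step needs regioselectivity (secured by the tertiary allyl cation and by ring size), suppression of cationic oligomerisation of isoprene (low temperature, substoichiometric Lewis acid, fast intramolecular capture) and survival of the β-benzyloxy ketone (cold bicarbonate quench).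

Step 2
Reactants: 5 (3R,5S)-5-(benzyloxy)-3-methyl-3-vinylcyclohexan-1-one; 6 methyl bromoacetate
Product: 8 methyl [2-(benzyloxy)-4-methyl-6-oxo-4-vinylcyclohexyl]acetate (C7 side chain trans to the C8 benzyloxy group, both equatorial), via lithium enolate 7 (not isolated)
Conditions: LiN(iPr)2, THF, −78 °C; 6, DMPU, −78 → −40 °C
Reagents that add atoms: none
Why: Kinetic deprotonation takes the unhindered C7 methylene and not the neopentyl C5 position, and SN2 alkylation of the lithium enolate by the α-bromo ester (enolate alkylation) occurs anti to the adjacent C8 benzyloxy group, which is also the thermodynamically preferred diequatorial arrangement, while the low temperature keeps E1cB loss of benzyl alcohol slow.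

Step 3
Reactants: 9 2-bromoprop-2-en-1-ol
Product: 10 [(2-bromoprop-2-en-1-yl)oxy]triisopropylsilane
Conditions: iPr3SiCl, imidazole, DMF, 0 → 25 °C
Reagents that add atoms: triisopropylsilyl chloride, CC(C)[Si](Cl)(C(C)C)C(C)C
Why: Imidazole-assisted silyl ether formation at a primary alcohol; the triisopropylsilyl ether is chosen because it should survive the strong base of step 4 and the BCl3 of step 8.

Step 4
Reactants: 8 methyl [2-(benzyloxy)-4-methyl-6-oxo-4-vinylcyclohexyl]acetate; 10 [(2-bromoprop-2-en-1-yl)oxy]triisopropylsilane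
Product: 13 methyl [2-(benzyloxy)-4-methyl-6-oxo-5-{3-[(triisopropylsilyl)oxy]prop-1-en-2-yl}-4-vinylcyclohexyl]acetate (C5 alkenyl group equatorial, cis to the C10 methyl, trans to vinyl), via lithium enolate 11 (not isolated), via lithium dienolate 12 (not isolated)
Conditions: LiN(SiMe3)2 (2.2 equiv), THF, −78 °C; 10, Pd(OAc)2 (5 mol%), [HP(tBu)3]BF4 (10 mol%), toluene, −78 → 25 °C; NH4Cl (aq.)
Reagents that add atoms: none
Why: Palladium-catalysed α-alkenylation of a ketone enolate (enolate cross-coupling): the amide base kinetically deprotonates the C5 methylene (C7 is now a shielded methine), zerovalent palladium inserts into the C–Br bond of 10, the enolate replaces bromide on palladium and reductive elimination forms C5–C4, the second equivalent of base stores the more acidic product as dienolate 12 so that neither double coupling nor migration of C4=C3 into conjugation occurs, and protonation of 12 at C5 anti to the axial C10 methyl places the alkenyl group equatorial, which is also the more stable epimer.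

Step 5
Reactants: 13 C5-alkenyl ketone
Product: 14 methyl [2-(benzyloxy)-6-hydroxy-4-methyl-5-{3-[(triisopropylsilyl)oxy]prop-1-en-2-yl}-4-vinylcyclohexyl]acetate (C6 hydroxyl equatorial, trans to both neighbours, cis to O8)
Conditions: SmI2 (3 equiv), H2O, THF, 0 → 25 °C
Reagents that add atoms: none
Why: Single-electron (ketyl) reduction by SmI2 is governed by product stability: the intermediate places its bulky O–Sm group equatorial, away from the syn-axial C10 methyl, and is protonated axially, which should give the equatorial C6 alcohol where hydride reagents would be steered to the axial epimer; without an amine additive the ester and the alkenes are not reduced, and the trans hydroxy ester should not lactonise spontaneously.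

Step 6
Reactants: 14 C6 alcohol
Product: 15 C6 tert-butyldimethylsilyl ether of 14
Conditions: tBuMe2SiOTf, 2,6-lutidine, CH2Cl2, −78 → 0 °C
Reagents that add atoms: tert-butyldimethylsilyl trifluoromethanesulfonate, CC(C)(C)[Si](C)(C)OS(=O)(=O)C(F)(F)F
Why: Silyl triflate silylation of a hindered secondary alcohol; the ether blocks lactonisation onto C12, removes the acidic proton before the ester enolate chemistry and later leaves O8 as the only free hydroxyl.

Step 7
Reactants: 15 C6 silyl ether
Product: 19 methyl 2-[2-(benzyloxy)-6-(tert-butyldimethylsilyloxy)-4-methyl-5-{3-[(triisopropylsilyl)oxy]prop-1-en-2-yl}-4-vinylcyclohexyl]acrylate, via lithium ester enolate 16 (not isolated), via Mannich base 17 (not isolated), via trimethylammonium iodide 18 (not isolated)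
Conditions: LiN(iPr)2, THF, −78 °C; (CH2=NMe2)I, −78 → 0 °C; MeI, MeOH, 25 °C; DBU, CH2Cl2, 25 °C
Reagents that add atoms: N,N-dimethylmethyleneiminium iodide, C=[N+](C)C.[I-]
Why: Ester α-methylenation by the Mannich route: the ester enolate 16 (no β-leaving group, so no elimination) is aminomethylated, N-methylation turns the amine into a leaving group, and E1cB elimination with DBU forms C11=C13 without creating a stereocentre.

Step 8
Reactants: 19 benzyl ether acrylate
Product: 20 C8 alcohol (free 8-hydroxyl; 6-O-silyl, 15-O-silyl, methyl acrylate retained)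
Conditions: BCl3 (3 equiv), C6HMe5 (5 equiv), CH2Cl2, −78 °C; NaHCO3 (aq.)
Reagents that add atoms: none
Why: Lewis-acid cleavage of the benzyl ether with pentamethylbenzene as a non-basic benzyl-cation scavenger replaces hydrogenolysis, which the three C=C bonds forbid; at −78 °C the bulky silyl ethers, the methyl ester and the alkenes should persist.

Step 9
Reactants: 21 methyl 2-(hydroxymethyl)acrylate
Product: 22 methyl 2-{[(tert-butyldimethylsilyl)oxy]methyl}acrylate
Conditions: tBuMe2SiCl, imidazole, CH2Cl2, 0 → 25 °C
Reagents that add atoms: tert-butyldimethylsilyl chloride, CC(C)(C)[Si](C)(C)Cl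
Why: Routine silyl ether formation at the primary allylic alcohol, so that the acid partner cannot acylate itself.

Step 10
Reactants: 22 methyl 2-{[(tert-butyldimethylsilyl)oxy]methyl}acrylate
Product: 24 2-{[(tert-butyldimethylsilyl)oxy]methyl}acrylic acid, via lithium carboxylate 23 (not isolated)
Conditions: LiOH, THF/H2O, 0 °C; HCl (aq.) to pH 4, 0 °C
Reagents that add atoms: lithium hydroxide, [Li+].[OH-]
Why: Saponification (acyl–oxygen ester hydrolysis) at 0 °C followed by careful acidification should leave the silyl ether in place.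

Step 11
Reactants: 20 C8 alcohol; 24 2-{[(tert-butyldimethylsilyl)oxy]methyl}acrylic acid
Product: 26 tris-silyl ether of elemacarmanin (O6 tert-butyldimethylsilyl, O15 triisopropylsilyl, acyl CH2O tert-butyldimethylsilyl), via O-acylisourea 25 (not isolated)
Conditions: DCC, DMAP (cat.), CH2Cl2, 0 → 25 °C
Reagents that add atoms: none
Why: Steglich esterification: DCC activates the acid as O-acylisourea 25 and DMAP transfers the acyl group to the only free hydroxyl (O8), the C8 configuration being untouched because its C–O bond is not broken.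

Step 12
Reactants: 26 tris-silyl ether
Product: 27 elemacarmanin
Conditions: HF·pyridine, pyridine, THF, 0 → 25 °C
Reagents that add atoms: none
Why: Fluoride-mediated cleavage of all three silyl ethers (global desilylation) under buffered, weakly acidic conditions, chosen to avoid acyl migration, conjugate addition to the two acrylate units and lactonisation of the C6 hydroxyl onto C12.

**Compound list**

1 | 3-(benzyloxy)cyclobutan-1-one | O=C1CC(OCc2ccccc2)C1 | starting material
2 | isoprene (2-methylbuta-1,3-diene) | C=CC(C)=C | starting material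
3 | ring-opened titanium enolate/oxocarbenium zwitterion on BINOLate–TiCl2 | C=C(CC=[O+]Cc1ccccc1)O[Ti-]2(Cl)(Cl)Oc1ccc3ccccc3c1-c1c(O2)ccc3ccccc13 | intermediate
4 | tertiary allyl cation after C8–C9 bond formation (titanium enolate intact) | C=C(C[C@@H](OCc1ccccc1)C[C+](C)C=C)O[Ti-]2(Cl)(Cl)Oc1ccc3ccccc3c1-c1c(O2)ccc3ccccc13 | intermediate
5 | (3R,5S)-5-(benzyloxy)-3-methyl-3-vinylcyclohexan-1-one, benzyloxy and vinyl cis | C=C[C@]1(C)C[C@H](OCc2ccccc2)CC(=O)C1 | intermediate
6 | methyl bromoacetate | COC(=O)CBr | starting material
7 | lithium enolate of 5 (C6=C7) | C=C[C@]1(C)C[C@H](OCc2ccccc2)C=C(O[Li])C1 | intermediate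
8 | methyl [2-(benzyloxy)-4-methyl-6-oxo-4-vinylcyclohexyl]acetate, C7 chain trans to benzyloxy | C=C[C@]1(C)C[C@H](OCc2ccccc2)[C@@H](CC(=O)OC)C(=O)C1 | intermediate
9 | 2-bromoprop-2-en-1-ol | C=C(Br)CO | starting material
10 | [(2-bromoprop-2-en-1-yl)oxy]triisopropylsilane | C=C(Br)CO[Si](C(C)C)(C(C)C)C(C)C | intermediate
11 | lithium enolate of 8 (C5=C6) | C=C[C@]1(C)C[C@H](OCc2ccccc2)[C@@H](CC(=O)OC)C(O[Li])=C1 | intermediate
12 | lithium dienolate of 13 | C=C[C@]1(C)C[C@H](OCc2ccccc2)[C@@H](CC(=O)OC)C(O[Li])=C1C(=C)CO[Si](C(C)C)(C(C)C)C(C)C | intermediate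
13 | C5-alkenyl ketone, alkenyl group cis to methyl and equatorial | C=C[C@]1(C)C[C@H](OCc2ccccc2)[C@@H](CC(=O)OC)C(=O)[C@H]1C(=C)CO[Si](C(C)C)(C(C)C)C(C)C | intermediate
14 | C6 alcohol, hydroxyl equatorial, trans to the C5 and C7 groups | C=C[C@]1(C)C[C@H](OCc2ccccc2)[C@@H](CC(=O)OC)[C@H](O)[C@H]1C(=C)CO[Si](C(C)C)(C(C)C)C(C)C | intermediate
15 | C6 tert-butyldimethylsilyl ether of 14 | C=C[C@]1(C)C[C@H](OCc2ccccc2)[C@@H](CC(=O)OC)[C@H](O[Si](C)(C)C(C)(C)C)[C@H]1C(=C)CO[Si](C(C)C)(C(C)C)C(C)C | intermediate
16 | lithium ester enolate of 15 | C=C[C@]1(C)C[C@H](OCc2ccccc2)[C@@H](C=C(OC)O[Li])[C@H](O[Si](C)(C)C(C)(C)C)[C@H]1C(=C)CO[Si](C(C)C)(C(C)C)C(C)C | intermediate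
17 | Mannich base (C11–CH2NMe2, both C11 epimers) | C=C[C@]1(C)C[C@H](OCc2ccccc2)[C@@H](C(CN(C)C)C(=O)OC)[C@H](O[Si](C)(C)C(C)(C)C)[C@H]1C(=C)CO[Si](C(C)C)(C(C)C)C(C)C | intermediate
18 | trimethylammonium iodide from 17 | C=C[C@]1(C)C[C@H](OCc2ccccc2)[C@@H](C(C[N+](C)(C)C)C(=O)OC)[C@H](O[Si](C)(C)C(C)(C)C)[C@H]1C(=C)CO[Si](C(C)C)(C(C)C)C(C)C.[I-] | intermediate
19 | methyl acrylate with O8 benzyl, O6 tert-butyldimethylsilyl, O15 triisopropylsilyl | C=C[C@]1(C)C[C@H](OCc2ccccc2)[C@@H](C(=C)C(=O)OC)[C@H](O[Si](C)(C)C(C)(C)C)[C@H]1C(=C)CO[Si](C(C)C)(C(C)C)C(C)C | intermediate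
20 | C8 alcohol | C=C[C@]1(C)C[C@H](O)[C@@H](C(=C)C(=O)OC)[C@H](O[Si](C)(C)C(C)(C)C)[C@H]1C(=C)CO[Si](C(C)C)(C(C)C)C(C)C | intermediate
21 | methyl 2-(hydroxymethyl)acrylate | C=C(CO)C(=O)OC | starting material
22 | methyl 2-{[(tert-butyldimethylsilyl)oxy]methyl}acrylate | C=C(CO[Si](C)(C)C(C)(C)C)C(=O)OC | intermediate
23 | lithium 2-{[(tert-butyldimethylsilyl)oxy]methyl}acrylate | C=C(CO[Si](C)(C)C(C)(C)C)C(=O)[O-].[Li+] | intermediate
24 | 2-{[(tert-butyldimethylsilyl)oxy]methyl}acrylic acid | C=C(CO[Si](C)(C)C(C)(C)C)C(=O)O | intermediate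
25 | O-acylisourea from 24 and DCC | C=C(CO[Si](C)(C)C(C)(C)C)C(=O)OC(=NC1CCCCC1)NC1CCCCC1 | intermediate
26 | tris-silyl ether of elemacarmanin | C=C[C@]1(C)C[C@H](OC(=O)C(=C)CO[Si](C)(C)C(C)(C)C)[C@@H](C(=C)C(=O)OC)[C@H](O[Si](C)(C)C(C)(C)C)[C@H]1C(=C)CO[Si](C(C)C)(C(C)C)C(C)C | intermediate
27 | elemacarmanin | C=C[C@]1(C)C[C@H](OC(=O)C(=C)CO)[C@@H](C(=C)C(=O)OC)[C@H](O)[C@H]1C(=C)CO | target

**Step count and risks**

Total step count: 12. Longest linear sequence: 9 steps (1, 2, 4, 5, 6, 7, 8, 11, 12).

Steps most likely to fail:

1. Step 1 (proposed new method). What may go wrong: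
- cationic oligomerisation of isoprene;
- proton loss or chloride capture at the allyl cation instead of ring closure;
- too little Lewis acidity to open the unsubstituted cyclobutanone;
- E1cB loss of benzyl alcohol from the product;
- poor enantio- or diastereofacial discrimination.

Fallback, known chemistry, from 1 back to 5: 1 is annulated under EtAlCl2 with 2-(trimethylsilyloxy)buta-1,3-diene, a silyl enol ether and so a partner of the established class, to 5-(benzyloxy)-3-(trimethylsilyloxy)-3-vinylcyclohexan-1-one F1. Mild acid (TsOH, CH2Cl2) expels trimethylsilanol from the tertiary allylic position and gives the dienone 5-(benzyloxy)-3-vinylcyclohex-2-en-1-one F2. Copper-catalysed 1,4-addition of MeMgBr (Cu(OTf)2 with an N-heterocyclic carbene ligand, conditions under which 3-alkenylcyclohexenones are attacked at the ring β-carbon and not at the vinyl terminus) enters anti to the benzyloxy group and gives racemic 5 with methyl trans and vinyl cis to O8. Preparative chromatography on a chiral stationary phase then separates 5 from its mirror image ent-5 F3.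

2. Step 4. What may go wrong:
- slow C–C bond formation at the neopentyl C5;
- enolate equilibration to the C7 enolate followed by E1cB loss of benzyloxide;
- competing coupling at the ester α-carbon.

Fallback from 8 back to 19, using the alkylation/methylenation logic already applied at C7: the kinetic C5 enolate of 8 (LiN(iPr)2, THF, −78 °C) is alkylated with tert-butyl bromoacetate. The electrophile should enter anti to the axial C10 methyl and give the C5-axial keto diester F4, which catalytic NaOMe in MeOH equilibrates to the all-equatorial keto diester F5. SmI2/H2O reduction as in step 5 gives the alcohol F6, and tBuMe2SiOTf/2,6-lutidine gives its silyl ether F7. Double deprotonation (LiN(iPr)2, 2.4 equiv) and the Mannich/quaternisation/elimination sequence of step 7 methylenate both ester α-carbons to the bis-acrylate F8. Me3SiOTf/2,6-lutidine then cleaves only the tert-butyl ester to the acrylic acid F9. This is reduced through its isobutyl carbonic mixed anhydride with NaBH4 to the allylic alcohol F10, and iPr3SiCl/imidazole returns to 19.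

3. Step 8. What may go wrong:
- cleavage or ionisation of the primary allylic silyl ether by the Lewis acid;
- chloride addition to the acrylate;
- incomplete cleavage at the hindered C8 ether.

Fallback from 19 back to 20, with no new compound: photo-oxidative debenzylation with DDQ (CH2Cl2/H2O, green light). It removes the benzylic hydride and releases benzaldehyde on hydrolysis, so no Lewis acid meets the silyl ethers or the acrylate.

Further compounds
F1 | step 1 | 5-(benzyloxy)-3-(trimethylsilyloxy)-3-vinylcyclohexan-1-one (racemic, both diastereomers) | C=CC1(O[Si](C)(C)C)CC(OCc2ccccc2)CC(=O)C1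
F2 | step 1 | 5-(benzyloxy)-3-vinylcyclohex-2-en-1-one (racemic) | C=CC1=CC(=O)CC(OCc2ccccc2)C1
F3 | step 1 | ent-5, (3S,5R)-5-(benzyloxy)-3-methyl-3-vinylcyclohexan-1-one | C=C[C@@]1(C)C[C@@H](OCc2ccccc2)CC(=O)C1
F4 | step 4 | C5-axial keto diester (tert-butoxycarbonylmethyl group trans to the C10 methyl) | C=C[C@]1(C)C[C@H](OCc2ccccc2)[C@@H](CC(=O)OC)C(=O)[C@@H]1CC(=O)OC(C)(C)C
F5 | step 4 | all-equatorial keto diester (C5 chain cis to the C10 methyl) | C=C[C@]1(C)C[C@H](OCc2ccccc2)[C@@H](CC(=O)OC)C(=O)[C@H]1CC(=O)OC(C)(C)C
F6 | step 4 | C6 alcohol of F5 (hydroxyl equatorial) | C=C[C@]1(C)C[C@H](OCc2ccccc2)[C@@H](CC(=O)OC)[C@H](O)[C@H]1CC(=O)OC(C)(C)C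
F7 | step 4 | C6 tert-butyldimethylsilyl ether of F6 | C=C[C@]1(C)C[C@H](OCc2ccccc2)[C@@H](CC(=O)OC)[C@H](O[Si](C)(C)C(C)(C)C)[C@H]1CC(=O)OC(C)(C)C
F8 | step 4 | bis-acrylate (tert-butyl ester at C15, methyl ester at C12) | C=C[C@]1(C)C[C@H](OCc2ccccc2)[C@@H](C(=C)C(=O)OC)[C@H](O[Si](C)(C)C(C)(C)C)[C@H]1C(=C)C(=O)OC(C)(C)C
F9 | step 4 | C15 acrylic acid | C=C[C@]1(C)C[C@H](OCc2ccccc2)[C@@H](C(=C)C(=O)OC)[C@H](O[Si](C)(C)C(C)(C)C)[C@H]1C(=C)C(=O)O
F10 | step 4 | C15 allylic alcohol | C=C[C@]1(C)C[C@H](OCc2ccccc2)[C@@H](C(=C)C(=O)OC)[C@H](O[Si](C)(C)C(C)(C)C)[C@H]1C(=C)CO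
F0 | step 8 | none | none
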